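**Retrosynthetic overview**
1. Target 30 ⇐ O-debenzylation of 29; the flavonol pyranone is closed last, by a one-pot Claisen–Schmidt/Algar–Flynn–Oyamada sequence from aldehyde 21 and ring-A ketone 26.
2. 21 ⇐ bromo alcohol 18 ⇐ trans ester 17 ⇐ oxidative ring contraction (1,2-aryl shift, chromanone → dihydrobenzofuran) of (R)-flavanone 15; C2 controls C3.
3. 15 ⇐ enantioselective rhodium-catalysed 1,4-arylation of chromone 11 with the arylzinc made from bromide 4 (proposed new step).
4. 11 ⇐ 4-bromophenol (Fries, iodination, Cu C–O coupling, enaminone cyclisation); 4 ⇐ catechol; 26 ⇐ resorcinol (acylation, benzylation, directed C–H borylation/oxidation).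
5. Ring order: chromone pyranone → contracted to the dihydrofuran → flavonol pyranone.

Assumption: the SMILES is read as the (2R,3S)-trans dihydrobenzofuran, and that isomer is made.

**Route**

Step 1
Reactants: 1 catechol (benzene-1,2-diol)
Product: 2 guaiacol (2-methoxyphenol)
Conditions: MeI (1.0 equiv), K2CO3 (1.0 equiv), acetone, reflux
Reagents that add atoms: iodomethane, CI
Why: Williamson mono-O-methylation; one equivalent of MeI gives mainly the mono-ether, and veratrole and unreacted catechol are removed by NaOH partition and distillation.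

Step 2
Reactants: 2 guaiacol
Product: 3 4-bromo-2-methoxyphenol
Conditions: NBS (1.0 equiv), MeCN, 0 °C → rt
Reagents that add atoms: N-bromosuccinimide, O=C1CCC(=O)N1Br
Why: Electrophilic aromatic bromination; the free OH is the stronger para director, so Br enters para to OH.

Step 3
Reactants: 3 4-bromo-2-methoxyphenol
Product: 4 1-(benzyloxy)-4-bromo-2-methoxybenzene
Conditions: BnBr (1.1 equiv), K2CO3, acetone, reflux
Reagents that add atoms: benzyl bromide, BrCc1ccccc1
Why: Williamson O-benzylation protects the phenol for the organometallic and oxidative steps.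

Step 4
Reactants: 5 4-bromophenol
Product: 7 1-(5-bromo-2-hydroxyphenyl)ethanone, via aryl acetate 6 (not isolated)
Conditions: AcCl (1.1 equiv), 60 °C; then AlCl3 (1.6 equiv), 140 °C, 2 h; ice/HCl
Reagents that add atoms: acetyl chloride, CC(=O)Cl
Why: O-acetylation then Fries rearrangement; the para position is blocked by Br, so the acetyl group shifts ortho to oxygen.

Step 5
Reactants: 7 1-(5-bromo-2-hydroxyphenyl)ethanone
Product: 8 1-(5-bromo-2-hydroxy-3-iodophenyl)ethanone
Conditions: NIS (1.05 equiv), p-TsOH (cat.), MeCN, rt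
Reagents that add atoms: N-iodosuccinimide, O=C1CCC(=O)N1I
Why: Electrophilic iodination; C3 (ortho to OH) is the only activated free position.

Step 6
Reactants: 8 1-(5-bromo-2-hydroxy-3-iodophenyl)ethanone
Product: 9 1-[3-(benzyloxy)-5-bromo-2-hydroxyphenyl]ethanone
Conditions: BnOH (4 equiv), CuI (10 mol%), 3,4,7,8-tetramethyl-1,10-phenanthroline (20 mol%), Cs2CO3 (2.5 equiv), toluene, 90 °C
Reagents that add atoms: benzyl alcohol, OCc1ccccc1
Why: Ullmann-type copper-catalysed C–O coupling; C–I reacts far faster than C–Br, as in the classical alkoxylation of ortho-iodophenols.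

Step 7
Reactants: 9 1-[3-(benzyloxy)-5-bromo-2-hydroxyphenyl]ethanone
Product: 11 8-(benzyloxy)-6-bromo-4H-chromen-4-one, via enaminone 10 (not isolated)
Conditions: Me2NCH(OMe)2, toluene, 100 °C; then conc. HCl, CH2Cl2, 40 °C
Reagents that add atoms: N,N-dimethylformamide dimethyl acetal, COC(OC)N(C)C
Why: Enaminone formation then acid-promoted cyclisation with loss of Me2NH (standard chromone synthesis).

Step 8
Reactants: 4 1-(benzyloxy)-4-bromo-2-methoxybenzene; 11 8-(benzyloxy)-6-bromo-4H-chromen-4-one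
Product: 15 (2R)-8-(benzyloxy)-2-[4-(benzyloxy)-3-methoxyphenyl]-6-bromo-2,3-dihydro-4H-chromen-4-one, via arylmagnesium bromide 12 (not isolated), via arylzinc chloride 13 (not isolated), via silyl enol ether 14 (not isolated)
Conditions: 4 (1.6 equiv), Mg, THF, 45 °C; ZnCl2 (1.7 equiv), 0 °C → rt; then 11, [RhCl(C2H4)2]2 (1.5 mol%), (R)-BINAP (3.3 mol%), Me3SiCl (2 equiv), THF, 20 °C; 1 M HCl
Reagents that add atoms: none
Why: Proposed new method: rhodium/BINAP-catalysed enantioselective 1,4-addition of arylzinc chlorides with Me3SiCl trapping is established for cycloalkenones, 2,3-dihydro-4-pyridones and 4-quinolones (closest known reaction type) but not for chromones, where only aqueous boronic-acid additions are known; ArZnCl transmetalates to the monovalent-rhodium chloride, aryl–Rh adds across C2=C3 of 11 on the face selected by (R)-BINAP (predicted 2R from the quinolone and cyclohexenone cases, to be verified by chiral HPLC and the ligand antipode swapped if needed), and Me3SiCl silylates the oxa-π-allyl rhodium to give 14 and regenerate Rh–Cl, so the anhydrous base-free medium avoids pyranone ring opening and retro-oxa-Michael racemisation and leaves both C–Br bonds intact; acid hydrolysis of 14 gives 15 with the C2 stereocentre set.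

Step 9
Reactants: 15 (2R)-8-(benzyloxy)-2-[4-(benzyloxy)-3-methoxyphenyl]-6-bromo-2,3-dihydro-4H-chromen-4-one
Product: 17 methyl (2R,3R)-7-(benzyloxy)-2-[4-(benzyloxy)-3-methoxyphenyl]-5-bromo-2,3-dihydro-1-benzofuran-3-carboxylate, via methyl enol ether 16 (not isolated)
Conditions: PhI(OAc)2 (1.3 equiv), H2SO4 (2 equiv), HC(OMe)3/CH2Cl2, 0 °C → rt
Reagents that add atoms: trimethyl orthoformate, COC(OC)OC
Why: Oxidative ring contraction of a flavanone by a trivalent-iodine reagent: enol ether 16 is attacked at C3 by the iodane, methanol adds at C4, and the ring-A carbon C4a migrates from C4 to C3 with loss of PhI (1,2-aryl shift) to give the ester; C2 is untouched (R retained) and C3 forms trans to the aryl group (3R), which is also the thermodynamic arrangement.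

Step 10
Reactants: 17 methyl (2R,3R)-7-(benzyloxy)-2-[4-(benzyloxy)-3-methoxyphenyl]-5-bromo-2,3-dihydro-1-benzofuran-3-carboxylate
Product: 18 [(2R,3S)-7-(benzyloxy)-2-[4-(benzyloxy)-3-methoxyphenyl]-5-bromo-2,3-dihydro-1-benzofuran-3-yl]methanol
Conditions: LiAlH4 (1.2 equiv), THF, 0 °C, 30 min
Reagents that add atoms: none
Why: Hydride reduction of the ester to the primary alcohol; the aryl bromide is inert at 0 °C and both stereocentres are untouched (3R → 3S is only a change of descriptor).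

Step 11
Reactants: 18 [(2R,3S)-7-(benzyloxy)-2-[4-(benzyloxy)-3-methoxyphenyl]-5-bromo-2,3-dihydro-1-benzofuran-3-yl]methanol
Product: 21 (2R,3S)-7-(benzyloxy)-2-[4-(benzyloxy)-3-methoxyphenyl]-3-(hydroxymethyl)-2,3-dihydro-1-benzofuran-5-carbaldehyde, via dilithio species 19 (not isolated), via lithium hemiaminolate 20 (not isolated)
Conditions: n-BuLi (2.3 equiv), THF, −78 °C; DMF (5 equiv), −78 → 0 °C; H2O
Reagents that add atoms: N,N-dimethylformamide, CN(C)C=O
Why: Alkoxide formation, fast Br/Li exchange and Bouveault-type formylation with DMF; no stereocentre carries an acidic hydrogen, so both are preserved.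

Step 12
Reactants: 22 resorcinol (benzene-1,3-diol)
Product: 23 1-(2,4-dihydroxyphenyl)ethanone
Conditions: AcOH, ZnCl2 (1.2 equiv), 145 °C
Reagents that add atoms: acetic acid, CC(=O)O
Why: Nencki (Friedel–Crafts) acylation at C4, the position ortho/para to both hydroxyls.

Step 13
Reactants: 23 1-(2,4-dihydroxyphenyl)ethanone
Product: 24 1-[2,4-bis(benzyloxy)phenyl]ethanone
Conditions: BnBr (2.4 equiv), K2CO3 (3 equiv), DMF, 80 °C
Reagents that add atoms: benzyl bromide, BrCc1ccccc1
Why: Williamson benzylation of both phenols; DMF and heat are needed for the hydrogen-bonded ortho OH.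

Step 14
Reactants: 24 1-[2,4-bis(benzyloxy)phenyl]ethanone
Product: 26 1-[2,4-bis(benzyloxy)-6-hydroxyphenyl]ethanone, via pinacol boronate 25 (not isolated)
Conditions: B2pin2 (1.1 equiv), [Ir(OMe)(cod)]2 (1.5 mol%), AsPh3 (6 mol%), octane, 120 °C; then NaBO3·4H2O, THF/H2O, rt
Reagents that add atoms: sodium perborate, [Na+].[Na+].O[B-]1(O)OO[B-](O)(O)OO1
Why: Ketone-directed iridium-catalysed ortho C–H borylation (the carbonyl oxygen binds Ir and C6–H is the only ortho C–H), then mild boronate oxidation to the phenol; this installs the third ring-A oxygen.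

Step 15
Reactants: 21 (2R,3S)-7-(benzyloxy)-2-[4-(benzyloxy)-3-methoxyphenyl]-3-(hydroxymethyl)-2,3-dihydro-1-benzofuran-5-carbaldehyde; 26 1-[2,4-bis(benzyloxy)-6-hydroxyphenyl]ethanone
Product: 29 5,7-bis(benzyloxy)-2-[(2R,3S)-7-(benzyloxy)-2-[4-(benzyloxy)-3-methoxyphenyl]-3-(hydroxymethyl)-2,3-dihydro-1-benzofuran-5-yl]-3-hydroxy-4H-chromen-4-one, via chalcone 27 (not isolated), via dihydroflavonol 28 (not isolated)
Conditions: KOH (50% aq, 10 equiv), EtOH/THF, rt, 48 h; then H2O2 (30% aq, 6 equiv), 0 °C → rt; 1 M HCl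
Reagents that add atoms: hydrogen peroxide, OO
Why: Claisen–Schmidt condensation to the 2'-hydroxychalcone, then Algar–Flynn–Oyamada oxidative cyclisation in the same pot; the two transient stereocentres of 28 are destroyed on dehydrogenation and the benzofuran stereocentres are not touched.

Step 16
Reactants: 29 5,7-bis(benzyloxy)-2-[(2R,3S)-7-(benzyloxy)-2-[4-(benzyloxy)-3-methoxyphenyl]-3-(hydroxymethyl)-2,3-dihydro-1-benzofuran-5-yl]-3-hydroxy-4H-chromen-4-one
Product: 30 2,3-dehydrosilychristin, 3,5,7-trihydroxy-2-[(2R,3S)-7-hydroxy-2-(4-hydroxy-3-methoxyphenyl)-3-(hydroxymethyl)-2,3-dihydro-1-benzofuran-5-yl]-4H-chromen-4-one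
Conditions: H2 (1 atm), Pd/C (10%), THF/MeOH, rt, stopped after 4 equiv H2
Reagents that add atoms: none
Why: Hydrogenolysis of the four O-benzyl ethers; aryl benzyl ethers cleave faster than the cyclic benzylic C2–O bond or the chromenone C2=C3, so the stereocentres survive.

**Compound list**
1 | catechol (benzene-1,2-diol) | Oc1ccccc1O | starting material
2 | guaiacol (2-methoxyphenol) | COc1ccccc1O | intermediate
3 | 4-bromo-2-methoxyphenol | COc1cc(Br)ccc1O | intermediate
4 | 1-(benzyloxy)-4-bromo-2-methoxybenzene | COc1cc(Br)ccc1OCc1ccccc1 | intermediate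
5 | 4-bromophenol | Oc1ccc(Br)cc1 | starting material
6 | 4-bromophenyl acetate | CC(=O)Oc1ccc(Br)cc1 | intermediate
7 | 1-(5-bromo-2-hydroxyphenyl)ethanone | CC(=O)c1cc(Br)ccc1O | intermediate
8 | 1-(5-bromo-2-hydroxy-3-iodophenyl)ethanone | CC(=O)c1cc(Br)cc(I)c1O | intermediate
9 | 1-[3-(benzyloxy)-5-bromo-2-hydroxyphenyl]ethanone | CC(=O)c1cc(Br)cc(OCc2ccccc2)c1O | intermediate
10 | (E)-1-[3-(benzyloxy)-5-bromo-2-hydroxyphenyl]-3-(dimethylamino)prop-2-en-1-one | CN(C)/C=C/C(=O)c1cc(Br)cc(OCc2ccccc2)c1O | intermediate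
11 | 8-(benzyloxy)-6-bromo-4H-chromen-4-one | O=c1ccoc2c(OCc3ccccc3)cc(Br)cc12 | intermediate
12 | [4-(benzyloxy)-3-methoxyphenyl]magnesium bromide | COc1cc([Mg]Br)ccc1OCc1ccccc1 | intermediate
13 | [4-(benzyloxy)-3-methoxyphenyl]zinc chloride | COc1cc([Zn]Cl)ccc1OCc1ccccc1 | intermediate
14 | (2R)-8-(benzyloxy)-2-[4-(benzyloxy)-3-methoxyphenyl]-6-bromo-4-[(trimethylsilyl)oxy]-2H-chromene | COc1cc([C@H]2C=C(O[Si](C)(C)C)c3cc(Br)cc(OCc4ccccc4)c3O2)ccc1OCc1ccccc1 | intermediate
15 | (2R)-8-(benzyloxy)-2-[4-(benzyloxy)-3-methoxyphenyl]-6-bromo-2,3-dihydro-4H-chromen-4-one | COc1cc([C@H]2CC(=O)c3cc(Br)cc(OCc4ccccc4)c3O2)ccc1OCc1ccccc1 | intermediate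
16 | (2R)-8-(benzyloxy)-2-[4-(benzyloxy)-3-methoxyphenyl]-6-bromo-4-methoxy-2H-chromene | COc1cc([C@H]2C=C(OC)c3cc(Br)cc(OCc4ccccc4)c3O2)ccc1OCc1ccccc1 | intermediate
17 | methyl (2R,3R)-7-(benzyloxy)-2-[4-(benzyloxy)-3-methoxyphenyl]-5-bromo-2,3-dihydro-1-benzofuran-3-carboxylate (trans) | COc1cc([C@@H]2Oc3c(OCc4ccccc4)cc(Br)cc3[C@H]2C(=O)OC)ccc1OCc1ccccc1 | intermediate
18 | [(2R,3S)-7-(benzyloxy)-2-[4-(benzyloxy)-3-methoxyphenyl]-5-bromo-2,3-dihydro-1-benzofuran-3-yl]methanol | COc1cc([C@@H]2Oc3c(OCc4ccccc4)cc(Br)cc3[C@H]2CO)ccc1OCc1ccccc1 | intermediate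
19 | dilithio species of 18 (C5 aryllithium and lithium alkoxide) | COc1cc([C@@H]2Oc3c(OCc4ccccc4)cc([Li])cc3[C@H]2CO[Li])ccc1OCc1ccccc1 | intermediate
20 | dilithium salt of the DMF adduct of 19 (C5 α-(dimethylamino) alkoxide and primary alkoxide) | COc1cc([C@@H]2Oc3c(OCc4ccccc4)cc(C(O[Li])N(C)C)cc3[C@H]2CO[Li])ccc1OCc1ccccc1 | intermediate
21 | (2R,3S)-7-(benzyloxy)-2-[4-(benzyloxy)-3-methoxyphenyl]-3-(hydroxymethyl)-2,3-dihydro-1-benzofuran-5-carbaldehyde | COc1cc([C@@H]2Oc3c(OCc4ccccc4)cc(C=O)cc3[C@H]2CO)ccc1OCc1ccccc1 | intermediate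
22 | resorcinol (benzene-1,3-diol) | Oc1cccc(O)c1 | starting material
23 | 1-(2,4-dihydroxyphenyl)ethanone | CC(=O)c1ccc(O)cc1O | intermediate
24 | 1-[2,4-bis(benzyloxy)phenyl]ethanone | CC(=O)c1ccc(OCc2ccccc2)cc1OCc1ccccc1 | intermediate
25 | 1-[2,4-bis(benzyloxy)-6-(4,4,5,5-tetramethyl-1,3,2-dioxaborolan-2-yl)phenyl]ethanone | CC(=O)c1c(OCc2ccccc2)cc(OCc2ccccc2)cc1B1OC(C)(C)C(C)(C)O1 | intermediate
26 | 1-[2,4-bis(benzyloxy)-6-hydroxyphenyl]ethanone | CC(=O)c1c(O)cc(OCc2ccccc2)cc1OCc1ccccc1 | intermediate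
27 | (E)-1-[2,4-bis(benzyloxy)-6-hydroxyphenyl]-3-[(2R,3S)-7-(benzyloxy)-2-[4-(benzyloxy)-3-methoxyphenyl]-3-(hydroxymethyl)-2,3-dihydro-1-benzofuran-5-yl]prop-2-en-1-one | COc1cc([C@@H]2Oc3c(OCc4ccccc4)cc(/C=C/C(=O)c4c(O)cc(OCc5ccccc5)cc4OCc4ccccc4)cc3[C@H]2CO)ccc1OCc1ccccc1 | intermediate
28 | 5,7-bis(benzyloxy)-2-[(2R,3S)-7-(benzyloxy)-2-[4-(benzyloxy)-3-methoxyphenyl]-3-(hydroxymethyl)-2,3-dihydro-1-benzofuran-5-yl]-3-hydroxy-2,3-dihydro-4H-chromen-4-one (new C2/C3 centres trans, mixture) | COc1cc([C@@H]2Oc3c(OCc4ccccc4)cc(C4Oc5cc(OCc6ccccc6)cc(OCc6ccccc6)c5C(=O)C4O)cc3[C@H]2CO)ccc1OCc1ccccc1 | intermediate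
29 | 5,7-bis(benzyloxy)-2-[(2R,3S)-7-(benzyloxy)-2-[4-(benzyloxy)-3-methoxyphenyl]-3-(hydroxymethyl)-2,3-dihydro-1-benzofuran-5-yl]-3-hydroxy-4H-chromen-4-one | COc1cc([C@@H]2Oc3c(OCc4ccccc4)cc(-c4oc5cc(OCc6ccccc6)cc(OCc6ccccc6)c5c(=O)c4O)cc3[C@H]2CO)ccc1OCc1ccccc1 | intermediate
30 | 2,3-dehydrosilychristin | COc1cc([C@@H]2Oc3c(O)cc(-c4oc5cc(O)cc(O)c5c(=O)c4O)cc3[C@H]2CO)ccc1O | target

**Step count**
Total: 16 steps. Longest linear sequence: 10 steps (4, 5, 6, 7, 8, 9, 10, 11, 15, 16, from 4-bromophenol).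

**Three steps most likely to fail**

Step 8 (the proposed new step) may give low enantioselectivity, competing 1,2-addition or slow turnover on the chromone. The fallback uses known chemistry, sets out from 4 (with 11) and comes back at 15. Grignard 12 made from 4 is quenched with B(OMe)3 and hydrolysed to [4-(benzyloxy)-3-methoxyphenyl]boronic acid F1. F1 is then added to chromone 11 by the established divalent-palladium conjugate arylation of chromones (Pd(OCOCF3)2, tert-butyl pyridine–oxazoline ligand of the antipode that gives 2R, NH4PF6, H2O, 1,2-dichloroethane, 60 °C). This protocol tolerates aryl bromides and gives flavanone 15 directly.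

Step 9 may be diverted by migration of the electron-rich guaiacyl ring from C2 to C3 (isoflavone) or by dehydrogenation to the flavone. The fallback sets out from 15 and comes back at 17, and replaces the iodane chemistry by a Wolff ring contraction that does not depend on ring-B electronics. Nitrosation (isoamyl nitrite, HCl, EtOH) gives the 3-hydroxyimino flavanone F2. Chloramine (NH4OH/NaOCl, 0 °C, Forster reaction) converts it into the 3-diazo flavanone F3. Irradiation at 350 nm in MeOH gives the ring-contracted ester via the ketene as a cis/trans mixture. The cis isomer, methyl (2R,3S) ester F4, is equilibrated with NaOMe/MeOH to trans ester 17.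

Step 15 may give the aurone instead of the flavonol, a known bias of 6'-alkoxy chalcones in the Algar–Flynn–Oyamada reaction, or incomplete condensation. The fallback sets out from 21 and 26 and comes back at 29. Chalcone 27 is isolated after the KOH condensation and cyclised/dehydrogenated with I2 (10 mol%) in DMSO at 120 °C to the flavone F5. Dimethyldioxirane (acetone/CH2Cl2, 0 °C) epoxidises it to the flavone 2,3-epoxide F6, which a trace of p-TsOH opens to the 3-hydroxyflavone 29.

**Further compounds**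
F1 | step 8 | [4-(benzyloxy)-3-methoxyphenyl]boronic acid | COc1cc(B(O)O)ccc1OCc1ccccc1
F2 | step 9 | (2S)-8-(benzyloxy)-2-[4-(benzyloxy)-3-methoxyphenyl]-6-bromo-3-(hydroxyimino)-2,3-dihydro-4H-chromen-4-one (same spatial arrangement at C2 as 15; descriptor changes because C3 now outranks the aryl group) | COc1cc([C@H]2C(=NO)C(=O)c3cc(Br)cc(OCc4ccccc4)c3O2)ccc1OCc1ccccc1
F3 | step 9 | (2S)-8-(benzyloxy)-2-[4-(benzyloxy)-3-methoxyphenyl]-6-bromo-3-diazo-2,3-dihydro-4H-chromen-4-one | COc1cc([C@H]2C(=[N+]=[N-])C(=O)c3cc(Br)cc(OCc4ccccc4)c3O2)ccc1OCc1ccccc1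
F4 | step 9 | methyl (2R,3S)-7-(benzyloxy)-2-[4-(benzyloxy)-3-methoxyphenyl]-5-bromo-2,3-dihydro-1-benzofuran-3-carboxylate (cis) | COc1cc([C@@H]2Oc3c(OCc4ccccc4)cc(Br)cc3[C@@H]2C(=O)OC)ccc1OCc1ccccc1
F5 | step 15 | 5,7-bis(benzyloxy)-2-[(2R,3S)-7-(benzyloxy)-2-[4-(benzyloxy)-3-methoxyphenyl]-3-(hydroxymethyl)-2,3-dihydro-1-benzofuran-5-yl]-4H-chromen-4-one | COc1cc([C@@H]2Oc3c(OCc4ccccc4)cc(-c4cc(=O)c5c(OCc6ccccc6)cc(OCc6ccccc6)cc5o4)cc3[C@H]2CO)ccc1OCc1ccccc1
F6 | step 15 | 2,3-epoxide of F5 (4,6-bis(benzyloxy)-1a-aryl-1a,7a-dihydro-7H-oxireno[2,3-b]chromen-7-one, aryl as in F5) | COc1cc([C@@H]2Oc3c(OCc4ccccc4)cc(C45OC4C(=O)c4c(OCc6ccccc6)cc(OCc6ccccc6)cc4O5)cc3[C@H]2CO)ccc1OCc1ccccc1
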